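**Strategy.** The pyranone ring is opened at O1–C8a, which leaves ring A as the same 2,3-dihydroxy-4-methoxyphenyl unit as ring B. The key step exploits the free C5/C6 catechol of ring A, flanking the C4 ketone, with C8a para to the C6 hydroxyl: oxidation to the 5,6-quinone makes C8a a doubly activated acceptor, the C2 hydroxyl adds, and tautomerisation restores the 5,6-diol, so one operation closes the ring and forms O1–C8a. The precursor is an open-chain anti (2R,3R) β-hydroxy-α-methoxy aryl ketone with a free A-ring catechol and a benzyl-protected B-ring catechol, assembled by an aldol reaction of two fragments from one aldehyde.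

Key step: step 8

Assumption: aldehyde 1 is purchased, and the catalyst antipode for step 6 is fixed by a small-scale test with both antipodes (MTPA ester analysis of 9), because only the required Si-face attack on 8 is asserted here, not the catalyst descriptor.

**Step 1**
Reactants: 1 2,3-dihydroxy-4-methoxybenzaldehyde
Product: 2 2,3-bis[(tert-butyldimethylsilyl)oxy]-4-methoxybenzaldehyde
Conditions: TBSCl (2.5 equiv), imidazole (5 equiv), DMF, rt
Reagents that add atoms: tert-butyldimethylsilyl chloride, CC(C)(C)[Si](C)(C)Cl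
Why: Imidazole-promoted O-silylation of phenols; excess reagent in DMF should also silylate the hydrogen-bonded 2-OH, and the aryl silyl ethers withstand the organometallic, oxidation and Lewis-acid steps yet leave later with fluoride, without acid or base.

**Step 2**
Reactants: 2 2,3-bis[(tert-butyldimethylsilyl)oxy]-4-methoxybenzaldehyde; 3 chloromethyl methyl ether
Product: 5 rac-1-{2,3-bis[(tert-butyldimethylsilyl)oxy]-4-methoxyphenyl}-2-methoxyethan-1-ol, via methoxymethylmagnesium chloride 4 (not isolated)
Conditions: Mg, cat. HgCl2, THF, −25 °C; then 2, −25 → 0 °C; cold aq. NH4Cl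
Reagents that add atoms: none
Why: Grignard addition of an α-alkoxymethyl magnesium reagent to an aryl aldehyde; the reagent is made and used below −20 °C because it decomposes by α-elimination, the cold quench should forestall aryl-to-alkoxide silyl migration, and the racemic carbinol centre is removed in step 3.

**Step 3**
Reactants: 5 rac-1-{2,3-bis[(tert-butyldimethylsilyl)oxy]-4-methoxyphenyl}-2-methoxyethan-1-ol
Product: 6 1-{2,3-bis[(tert-butyldimethylsilyl)oxy]-4-methoxyphenyl}-2-methoxyethan-1-one
Conditions: Dess–Martin periodinane (1.3 equiv), pyridine, CH2Cl2, 0 °C → rt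
Reagents that add atoms: none
Why: Dess–Martin oxidation of a secondary benzylic alcohol to the ketone under buffered, near-neutral conditions that should leave the aryl silyl ethers and the α-methoxy group untouched.

**Step 4**
Reactants: 6 1-{2,3-bis[(tert-butyldimethylsilyl)oxy]-4-methoxyphenyl}-2-methoxyethan-1-one
Product: 7 (Z)-tert-butyl[(1-{2,3-bis[(tert-butyldimethylsilyl)oxy]-4-methoxyphenyl}-2-methoxyethenyl)oxy]dimethylsilane
Conditions: TBSOTf (1.3 equiv), Et3N (2 equiv), CH2Cl2, 0 °C
Reagents that add atoms: tert-butyldimethylsilyl trifluoromethanesulfonate, CC(C)(C)[Si](C)(C)OS(=O)(=O)C(F)(F)F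
Why: Soft enolisation with silyl triflate and amine at the only enolisable position gives the silyl enol ether; the Z isomer (aryl trans to OMe) is expected on steric grounds, and the geometry is not decisive for the open-transition-state aldol of step 6.

**Step 5**
Reactants: 1 2,3-dihydroxy-4-methoxybenzaldehyde
Product: 8 2,3-bis(benzyloxy)-4-methoxybenzaldehyde
Conditions: BnBr (2.4 equiv), K2CO3, DMF, 60 °C
Reagents that add atoms: benzyl bromide, BrCc1ccccc1
Why: Williamson ether synthesis on both phenols; the benzyl ethers make ring B inert to the oxidant of step 8 and are removed together in the last step.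

**Step 6**
Reactants: 7 (Z)-tert-butyl[(1-{2,3-bis[(tert-butyldimethylsilyl)oxy]-4-methoxyphenyl}-2-methoxyethenyl)oxy]dimethylsilane; 8 2,3-bis(benzyloxy)-4-methoxybenzaldehyde
Product: 9 (2R,3R)-3-[2,3-bis(benzyloxy)-4-methoxyphenyl]-1-{2,3-bis[(tert-butyldimethylsilyl)oxy]-4-methoxyphenyl}-3-hydroxy-2-methoxypropan-1-one
Conditions: SiCl4 (1.2 equiv), chiral binaphthyl-2,2′-diamine-derived pentamethylene-linked bisphosphoramide (5 mol %, antipode giving Si-face attack on 8), iPr2NEt (10 mol %), CH2Cl2, −78 °C; aq. NaHCO3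
Reagents that add atoms: none
Why: Lewis-base-catalysed, SiCl4-mediated enantioselective Mukaiyama aldol through an open transition state, which for silyl enol derivatives with a small α-methoxy group and a bulky acyl substituent favours the anti adduct; C3 is set by catalyst-controlled Si-face attack on the aldehyde and C2 by the anti topology.

**Step 7**
Reactants: 9 (2R,3R)-3-[2,3-bis(benzyloxy)-4-methoxyphenyl]-1-{2,3-bis[(tert-butyldimethylsilyl)oxy]-4-methoxyphenyl}-3-hydroxy-2-methoxypropan-1-one
Product: 10 (2R,3R)-3-[2,3-bis(benzyloxy)-4-methoxyphenyl]-1-(2,3-dihydroxy-4-methoxyphenyl)-3-hydroxy-2-methoxypropan-1-one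
Conditions: Et3N·3HF (4 equiv), THF, 0 °C → rt
Reagents that add atoms: none
Why: Fluoride cleavage of the two aryl silyl ethers with the nearly neutral amine–HF complex, which avoids the basic conditions that would epimerise C2 or trigger retro-aldol cleavage; benzyl and methyl ethers are inert.

**Step 8**
Reactants: 10 (2R,3R)-3-[2,3-bis(benzyloxy)-4-methoxyphenyl]-1-(2,3-dihydroxy-4-methoxyphenyl)-3-hydroxy-2-methoxypropan-1-one
Product: 12 (2R,3R)-2-[2,3-bis(benzyloxy)-4-methoxyphenyl]-5,6-dihydroxy-3,7-dimethoxychroman-4-one, via acyl ortho-quinone 11 (not isolated)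
Conditions: o-chloranil (1.0 equiv), CH2Cl2 (0.01 M), argon, dark, −40 °C → rt; then aq. Na2S2O4 wash
Reagents that add atoms: none
Why: Proposed new method: o-chloranil dehydrogenates the only free catechol (ring A) to the 3-acyl ortho-quinone 11, in which C8a is the β-carbon of both the C5 quinone carbonyl and the C4 ketone; the C2 hydroxyl adds there (oxa-Michael) and enolisation with loss of the C8a proton rearomatises ring A, so C8a–H is exchanged for C8a–O1 and the 5,6-diol is returned. The closest known reaction type is the oxidative cyclisation of catechols through intramolecular conjugate addition of a tethered N- or O-nucleophile to the ortho-quinone (cyclodopa formation, oxidative lactonisation of dihydrocaffeic acids). The pyranone ring closes in the 6-endo-trig mode, the C4a=C8a bond lying inside the new ring. No stereocentre is formed: C2 and C3 come unchanged from 10, and the trans (diequatorial) arrangement is also the thermodynamic one if C3 should enolise. The step needs oxidation of ring A only (secured by the benzyl ethers on ring B), attack at C8a and not at C8 (C8 would demand a seven-membered ring and lacks the second activating carbonyl) and 1,4- over 1,2-addition (hemiketalisation at C5 is equally reachable but reversible, whereas only the C8a adduct can aromatise). One equivalent of a non-basic oxidant at high dilution avoids retro-aldol cleavage and quinone dimerisation, redox exchange between over-oxidised product and unreacted 10 funnels material to 12, and the dithionite wash reduces any quinone that remains.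

**Step 9**
Reactants: 12 (2R,3R)-2-[2,3-bis(benzyloxy)-4-methoxyphenyl]-5,6-dihydroxy-3,7-dimethoxychroman-4-one
Product: 13 (2R,3R)-2-(2,3-dihydroxy-4-methoxyphenyl)-5,6-dihydroxy-3,7-dimethoxychroman-4-one
Conditions: H2 (1 atm), 10% Pd/C, EtOAc–THF, rt; filtration under argon
Reagents that add atoms: none
Why: Catalytic hydrogenolysis of the two aryl benzyl ethers; under 1 atm H2 in a neutral aprotic solvent the hydrogen-bonded aryl ketone and the cyclic benzylic C2–O1 bond should survive, and no stereocentre is touched.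

**Compound list**
1 | 2,3-dihydroxy-4-methoxybenzaldehyde | COc1ccc(C=O)c(O)c1O | starting material
2 | 2,3-bis[(tert-butyldimethylsilyl)oxy]-4-methoxybenzaldehyde | COc1ccc(C=O)c(O[Si](C)(C)C(C)(C)C)c1O[Si](C)(C)C(C)(C)C | intermediate
3 | chloromethyl methyl ether | COCCl | starting material
4 | methoxymethylmagnesium chloride | COC[Mg]Cl | intermediate (not isolated)
5 | rac-1-{2,3-bis[(tert-butyldimethylsilyl)oxy]-4-methoxyphenyl}-2-methoxyethan-1-ol (racemic) | COCC(O)c1ccc(OC)c(O[Si](C)(C)C(C)(C)C)c1O[Si](C)(C)C(C)(C)C | intermediate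
6 | 1-{2,3-bis[(tert-butyldimethylsilyl)oxy]-4-methoxyphenyl}-2-methoxyethan-1-one | COCC(=O)c1ccc(OC)c(O[Si](C)(C)C(C)(C)C)c1O[Si](C)(C)C(C)(C)C | intermediate
7 | (Z)-tert-butyl[(1-{2,3-bis[(tert-butyldimethylsilyl)oxy]-4-methoxyphenyl}-2-methoxyethenyl)oxy]dimethylsilane | CO/C=C(\O[Si](C)(C)C(C)(C)C)c1ccc(OC)c(O[Si](C)(C)C(C)(C)C)c1O[Si](C)(C)C(C)(C)C | intermediate
8 | 2,3-bis(benzyloxy)-4-methoxybenzaldehyde | COc1ccc(C=O)c(OCc2ccccc2)c1OCc1ccccc1 | intermediate
9 | (2R,3R)-3-[2,3-bis(benzyloxy)-4-methoxyphenyl]-1-{2,3-bis[(tert-butyldimethylsilyl)oxy]-4-methoxyphenyl}-3-hydroxy-2-methoxypropan-1-one | COc1ccc([C@@H](O)[C@@H](OC)C(=O)c2ccc(OC)c(O[Si](C)(C)C(C)(C)C)c2O[Si](C)(C)C(C)(C)C)c(OCc2ccccc2)c1OCc1ccccc1 | intermediate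
10 | (2R,3R)-3-[2,3-bis(benzyloxy)-4-methoxyphenyl]-1-(2,3-dihydroxy-4-methoxyphenyl)-3-hydroxy-2-methoxypropan-1-one | COc1ccc([C@@H](O)[C@@H](OC)C(=O)c2ccc(OC)c(O)c2O)c(OCc2ccccc2)c1OCc1ccccc1 | intermediate
11 | 3-{(2R,3R)-3-[2,3-bis(benzyloxy)-4-methoxyphenyl]-3-hydroxy-2-methoxypropanoyl}-6-methoxycyclohexa-3,5-diene-1,2-dione | COc1ccc([C@@H](O)[C@@H](OC)C(=O)C2=CC=C(OC)C(=O)C2=O)c(OCc2ccccc2)c1OCc1ccccc1 | intermediate (not isolated)
12 | (2R,3R)-2-[2,3-bis(benzyloxy)-4-methoxyphenyl]-5,6-dihydroxy-3,7-dimethoxychroman-4-one | COc1ccc([C@H]2Oc3cc(OC)c(O)c(O)c3C(=O)[C@@H]2OC)c(OCc2ccccc2)c1OCc1ccccc1 | intermediate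
13 | (2R,3R)-2-(2,3-dihydroxy-4-methoxyphenyl)-5,6-dihydroxy-3,7-dimethoxychroman-4-one | COc1ccc([C@H]2Oc3cc(OC)c(O)c(O)c3C(=O)[C@@H]2OC)c(O)c1O | target

**Step count.** Total: 9 steps. Longest linear sequence: 8 steps (1 → 2 → 5 → 6 → 7 → 9 → 10 → 12 → 13; steps 1, 2, 3, 4, 6, 7, 8, 9).

**Steps most likely to fail**

1. Step 8 (proposed new method). The ortho-quinone may be consumed before the hydroxyl closes onto C8a: by dimerisation or intermolecular addition, by hydride transfer from the carbinol C–H to the quinone, or by over-oxidation of the cyclised catechol followed by tautomerisation to the flavone. The fallback uses known chemistry: a halogen is placed at C8a beforehand and O1–C8a is closed by palladium-catalysed aryl C–O coupling. It sets out from 1 and comes back at 12. Compound 1 is protected with MOMCl/iPr2NEt as 4-methoxy-2,3-bis(methoxymethoxy)benzaldehyde F1. In situ α-amino alkoxide formation (lithium N,N,N′-trimethylethylenediamide) directs ortho-lithiation (n-BuLi) to C6, and quenching with BrCF2CF2Br should give 6-bromo-4-methoxy-2,3-bis(methoxymethoxy)benzaldehyde F2. Addition of 4 gives 1-[6-bromo-4-methoxy-2,3-bis(methoxymethoxy)phenyl]-2-methoxyethan-1-ol F3, and Dess–Martin oxidation gives 1-[6-bromo-4-methoxy-2,3-bis(methoxymethoxy)phenyl]-2-methoxyethan-1-one F4. LiHMDS/TBSCl gives (Z)-{[1-(6-bromo-4-methoxy-2,3-bis(methoxymethoxy)phenyl)-2-methoxyethenyl]oxy}(tert-butyl)dimethylsilane F5. The aldol of step 6 with 8 gives (2R,3R)-3-[2,3-bis(benzyloxy)-4-methoxyphenyl]-1-[6-bromo-4-methoxy-2,3-bis(methoxymethoxy)phenyl]-3-hydroxy-2-methoxypropan-1-one F6. Intramolecular etherification (Pd(OAc)2, bulky biaryl di-tert-butylphosphine, K3PO4, toluene, 60 °C) gives (2R,3R)-2-[2,3-bis(benzyloxy)-4-methoxyphenyl]-3,7-dimethoxy-5,6-bis(methoxymethoxy)chroman-4-one F7. HCl in MeOH then removes the MOM groups to give 12.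

2. Step 6. Face discrimination or anti/syn discrimination may be insufficient, because the enol silane is ketone-derived while the closest anti-selective cases are ester-derived; addition to the electron-rich aldehyde may also be sluggish. The fallback sets out from 7 and 8 and comes back at 9. The two are combined with SiCl4 and catalytic achiral HMPA to give racemic anti aldol, that is 9 together with (2S,3S)-3-[2,3-bis(benzyloxy)-4-methoxyphenyl]-1-{2,3-bis[(tert-butyldimethylsilyl)oxy]-4-methoxyphenyl}-3-hydroxy-2-methoxypropan-1-one F8. Any syn isomer is removed on silica, and the enantiomers are separated by preparative SFC on a polysaccharide chiral phase.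

3. Step 2. The α-alkoxy Grignard reagent may decompose by α-elimination before it adds, and a silyl group may migrate from the aryl oxygen to the new alkoxide. The fallback sets out from 2 and comes back at 6, so step 3 is not needed. Pinnick oxidation of 2 gives 2,3-bis[(tert-butyldimethylsilyl)oxy]-4-methoxybenzoic acid F9. The acid chloride ((COCl)2, cat. DMF) with trimethylsilyldiazomethane gives 1-{2,3-bis[(tert-butyldimethylsilyl)oxy]-4-methoxyphenyl}-2-diazoethan-1-one F10. Rh2(OAc)4-catalysed O–H insertion into methanol then gives 6.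

**Further compounds**
F1 | step 8 | 4-methoxy-2,3-bis(methoxymethoxy)benzaldehyde | COCOc1c(C=O)ccc(OC)c1OCOC
F2 | step 8 | 6-bromo-4-methoxy-2,3-bis(methoxymethoxy)benzaldehyde | COCOc1c(C=O)c(Br)cc(OC)c1OCOC
F3 | step 8 | 1-[6-bromo-4-methoxy-2,3-bis(methoxymethoxy)phenyl]-2-methoxyethan-1-ol (racemic) | COCC(O)c1c(Br)cc(OC)c(OCOC)c1OCOC
F4 | step 8 | 1-[6-bromo-4-methoxy-2,3-bis(methoxymethoxy)phenyl]-2-methoxyethan-1-one | COCC(=O)c1c(Br)cc(OC)c(OCOC)c1OCOC
F5 | step 8 | (Z)-{[1-(6-bromo-4-methoxy-2,3-bis(methoxymethoxy)phenyl)-2-methoxyethenyl]oxy}(tert-butyl)dimethylsilane | CO/C=C(\O[Si](C)(C)C(C)(C)C)c1c(Br)cc(OC)c(OCOC)c1OCOC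
F6 | step 8 | (2R,3R)-3-[2,3-bis(benzyloxy)-4-methoxyphenyl]-1-[6-bromo-4-methoxy-2,3-bis(methoxymethoxy)phenyl]-3-hydroxy-2-methoxypropan-1-one | COc1ccc([C@@H](O)[C@@H](OC)C(=O)c2c(Br)cc(OC)c(OCOC)c2OCOC)c(OCc2ccccc2)c1OCc1ccccc1
F7 | step 8 | (2R,3R)-2-[2,3-bis(benzyloxy)-4-methoxyphenyl]-3,7-dimethoxy-5,6-bis(methoxymethoxy)chroman-4-one | COc1ccc([C@H]2Oc3cc(OC)c(OCOC)c(OCOC)c3C(=O)[C@@H]2OC)c(OCc2ccccc2)c1OCc1ccccc1
F8 | step 6 | (2S,3S)-3-[2,3-bis(benzyloxy)-4-methoxyphenyl]-1-{2,3-bis[(tert-butyldimethylsilyl)oxy]-4-methoxyphenyl}-3-hydroxy-2-methoxypropan-1-one | COc1ccc([C@H](O)[C@H](OC)C(=O)c2ccc(OC)c(O[Si](C)(C)C(C)(C)C)c2O[Si](C)(C)C(C)(C)C)c(OCc2ccccc2)c1OCc1ccccc1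
F9 | step 2 | 2,3-bis[(tert-butyldimethylsilyl)oxy]-4-methoxybenzoic acid | COc1ccc(C(=O)O)c(O[Si](C)(C)C(C)(C)C)c1O[Si](C)(C)C(C)(C)C
F10 | step 2 | 1-{2,3-bis[(tert-butyldimethylsilyl)oxy]-4-methoxyphenyl}-2-diazoethan-1-one | COc1ccc(C(=O)C=[N+]=[N-])c(O[Si](C)(C)C(C)(C)C)c1O[Si](C)(C)C(C)(C)C
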